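**Strategy**

The 2,2-dimethyl-2H-pyran (ring A) is disconnected across C4–C4a and O1–C2. This exploits the fact that C4a and the oxygen on C8a form an enol-type C,O-bis-nucleophile of the 1,3,5-trioxygenated carbocycle (ring B), matched to the 1,3-bis-electrophile 3-methylbut-2-enal. The key step is a formal oxa-[3+3] annulation (Knoevenagel-type condensation, then oxa-6π electrocyclisation) on commercial 2,4,6-trihydroxybenzophenone, giving the aromatic 6-benzoylchromene in one operation. That chromene has one free ring carbon (C8), so double C-prenylation there is regiochemically forced and dearomatises ring B to the acyl-β-triketone of the target.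

Key step: step 1

Remark on the chemistry: the target is an enolised β-triketone. The 7-hydroxy-5-oxo form drawn and the 5-hydroxy-7-oxo form interconvert by proton transfer within the chelate and are treated as one compound. The target has no stereocentre (C8 carries two identical prenyl groups), so no stereocontrol is required. 2,4,6-Trihydroxybenzophenone is taken as a commercial starting material.

**Route**

Step 1
Reactants: 1 2,4,6-trihydroxybenzophenone; 2 3-methylbut-2-enal
Product: 4 (5,7-dihydroxy-2,2-dimethyl-2H-chromen-6-yl)(phenyl)methanone, via o-quinone methide 3 (not isolated)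
Conditions: 2 (1.0 equiv), ethylenediammonium diacetate (10 mol%), xylene, 140 °C
Reagents that add atoms: 3-methylbut-2-enal (compound 2), CC(C)=CC=O
Why: Ethylenediammonium diacetate converts 2 into its α,β-unsaturated iminium ion, to which C3 of 1 (ortho and para to three hydroxyls) adds in a Knoevenagel/Mannich-type 1,2-addition; loss of the amine gives the o-quinone methide 3, a 1-oxatriene, which undergoes thermal oxa-6π electrocyclisation to the chromene with rearomatisation as driving force. The closest known reaction type is the formal oxa-[3+3] annulation of phenols and 1,3-dicarbonyl compounds with enals to 2H-chromenes. The pyran ring is closed in the pericyclic mode, by disrotatory 6π electrocyclisation that forms O1–C2 after the C4–C4a bond has been made intermolecularly. No stereocentre arises because C2 carries two methyl groups. The step needs closure through the para oxygen and not an ortho oxygen, and mono- and not bis-annulation: the ortho hydroxyls are engaged in hydrogen bonding to the benzoyl carbonyl while the para oxygen is free and the most acidic, which should favour the 6-benzoyl isomer over the separable 8-benzoyl isomer, and one equivalent of 2 should limit a second annulation at C8. 1,2- over 1,4-addition to 2 is secured by iminium activation and by the β,β-disubstitution of the enal.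

Step 2
Reactants: 4 (5,7-dihydroxy-2,2-dimethyl-2H-chromen-6-yl)(phenyl)methanone; 5 prenyl bromide (1-bromo-3-methylbut-2-ene)
Product: 7 6-benzoyl-7-hydroxy-2,2-dimethyl-8,8-bis(3-methylbut-2-en-1-yl)-2H-chromen-5(8H)-one (the target), via 8-prenylchromene 6 (not isolated)
Conditions: 5 (2.5 equiv), NaOMe (3 equiv), MeOH, 0 °C to rt; then 1 M HCl
Reagents that add atoms: prenyl bromide (compound 5), CC(C)=CCBr
Why: Alkylative dearomatisation by two successive SN2 C-alkylations of the phenoxide at C8 (ortho to O7, para to O5, the only unsubstituted ring carbon), the reaction type that converts deoxyhumulones into lupulones; the protic medium should favour C- over O-alkylation, the acyl-bearing C6 is deactivated, and the new quaternary C8 carries two identical prenyl groups, so no stereocentre is set.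

**Compound list**

1 | 2,4,6-trihydroxybenzophenone | O=C(c1ccccc1)c1c(O)cc(O)cc1O | starting material
2 | 3-methylbut-2-enal (prenal) | CC(C)=CC=O | starting material
3 | 4-benzoyl-3,5-dihydroxy-6-(3-methylbut-2-en-1-ylidene)cyclohexa-2,4-dien-1-one (o-quinone methide, 1-oxatriene) | O=C1C=C(O)C(C(=O)c2ccccc2)=C(O)C1=CC=C(C)C | intermediate (not isolated)
4 | (5,7-dihydroxy-2,2-dimethyl-2H-chromen-6-yl)(phenyl)methanone | CC1(C)C=Cc2c(O)c(C(=O)c3ccccc3)c(O)cc2O1 | intermediate
5 | prenyl bromide (1-bromo-3-methylbut-2-ene) | CC(C)=CCBr | starting material
6 | (5,7-dihydroxy-2,2-dimethyl-8-(3-methylbut-2-en-1-yl)-2H-chromen-6-yl)(phenyl)methanone | CC(C)=CCc1c(O)c(C(=O)c2ccccc2)c(O)c2C=CC(C)(C)Oc12 | intermediate (not isolated)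
7 | 6-benzoyl-7-hydroxy-2,2-dimethyl-8,8-bis(3-methylbut-2-en-1-yl)-2H-chromen-5(8H)-one | CC(C)=CCC1(CC=C(C)C)C(O)=C(C(=O)c2ccccc2)C(=O)C2=C1OC(C)(C)C=C2 | target

**Summary**

Total step count: 2. Longest linear sequence: 2.

The route has only two steps, so both are ranked, the riskier first.

Step 1 (most likely to fail). Ring closure may proceed partly through an ortho oxygen, giving the 8-benzoyl regioisomer, and a second annulation at C8 may consume product. Fallback, setting out from 1 and coming back at 4: the para hydroxyl of 1, the only one not chelated to the benzoyl carbonyl and the most acidic, would be etherified with 3-chloro-3-methylbut-1-yne (K2CO3, KI, CuCl2 cat., acetone, reflux). This would give the aryl 1,1-dimethylpropargyl ether (2,6-dihydroxy-4-((2-methylbut-3-yn-2-yl)oxy)phenyl)(phenyl)methanone F1. Heating F1 (N,N-diethylaniline or xylene, 140–190 °C) would trigger propargyl Claisen rearrangement to C3, enolisation, 1,5-hydrogen shift and oxa-6π closure. Because both positions ortho to the ether oxygen are equivalent, 4 is the only chromene that can form.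

Step 2. O-Prenylation may compete with C-alkylation, and the second, quaternising alkylation may stall at 6. Fallback, setting out from 4 and coming back at 7: the quaternary centre would be built with the smaller, softer π-allyl electrophile. Tsuji–Trost allylation of 4 with allyl methyl carbonate and Pd(PPh3)4 (zerovalent palladium) in THF would pass through (8-allyl-5,7-dihydroxy-2,2-dimethyl-2H-chromen-6-yl)(phenyl)methanone F2 to 8,8-diallyl-6-benzoyl-7-hydroxy-2,2-dimethyl-2H-chromen-5(8H)-one F3. Double cross-metathesis of F3 with excess 2-methylbut-2-ene (second-generation Grubbs catalyst, RuCl2(=CHPh)(H2IMes)(PCy3), CH2Cl2, 40 °C) would convert both allyl groups into prenyl groups and give 7. The hindered cis-disubstituted C3=C4 alkene of ring A, flanked by the quaternary C2, should not take part.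

**Further compounds**

F1 | step 1 | (2,6-dihydroxy-4-((2-methylbut-3-yn-2-yl)oxy)phenyl)(phenyl)methanone | C#CC(C)(C)Oc1cc(O)c(C(=O)c2ccccc2)c(O)c1
F2 | step 2 | (8-allyl-5,7-dihydroxy-2,2-dimethyl-2H-chromen-6-yl)(phenyl)methanone | C=CCc1c(O)c(C(=O)c2ccccc2)c(O)c2C=CC(C)(C)Oc12
F3 | step 2 | 8,8-diallyl-6-benzoyl-7-hydroxy-2,2-dimethyl-2H-chromen-5(8H)-one | C=CCC1(CC=C)C(O)=C(C(=O)c2ccccc2)C(=O)C2=C1OC(C)(C)C=C2
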